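**Retrosynthetic overview**
1. The C(=O)–CH2–C(=O) unit is cut between the methylene carbon and the carbonyl carbon that carries the 4-hydroxyphenyl ring. In the precursor this aroyl group sits as an aryl ester on the C4' oxygen of ring A (the 2,4-dioxygenated ring), and base moves it from that oxygen to the acetyl carbon.
2. Enabling feature: the free phenolic OH on C4' of ring A, para to the acyl-bearing C1', beside the acidic carbon alpha to the ring-A ketone. This is the one OH that must be masked while the chelated C2'–OH is methylated, so the "protecting group" is the other half of the molecule, held as an activated aryl ester and released as the free C4' phenol when the C–C bond forms.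
3. Ring A pattern: the prenyl group enters C3' by aromatic Claisen rearrangement of the 4-O-(1,1-dimethylallyl) ether of 2,4-dihydroxyacetophenone, steered between the two oxygens by the chelated 2-OH/acetyl pair. 4-O-Aroylation and 2-O-methylation follow.
4. No ring is built: both benzene rings are bought (2,4-dihydroxyacetophenone, 4-hydroxybenzoic acid). After step 3 no acid and no hydrogenation touches the ortho-prenyl phenol.

Key step: step 7

Remark: the target has no stereocentre and no E/Z element; it is written as the diketo form but should exist largely as the chelated enol, which does not change the route.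

Step 1
Reactants: 1 1-(2,4-dihydroxyphenyl)ethan-1-one and 2 3-chloro-3-methylbut-1-yne
Product: 3 1-[2-hydroxy-4-(2-methylbut-3-yn-2-yloxy)phenyl]ethan-1-one
Conditions: K2CO3, KI (cat.), CuI (cat.), acetone, reflux
Reagents that add atoms: none
Why: Copper-assisted Williamson-type O-alkylation with the tertiary propargylic chloride should take place only at the 4-OH, because the 2-OH is held in a hydrogen bond to the acetyl group and is less nucleophilic.

Step 2
Reactants: 3 1-[2-hydroxy-4-(2-methylbut-3-yn-2-yloxy)phenyl]ethan-1-one
Product: 4 1-[2-hydroxy-4-(2-methylbut-3-en-2-yloxy)phenyl]ethan-1-one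
Conditions: H2 (1 atm), Lindlar catalyst, quinoline, EtOAc, rt
Reagents that add atoms: none
Why: Lindlar semihydrogenation should stop at the terminal alkene and leave the aryl ketone and the tertiary allylic ether untouched.

Step 3
Reactants: 4 1-[2-hydroxy-4-(2-methylbut-3-en-2-yloxy)phenyl]ethan-1-one
Product: 5 1-[2,4-dihydroxy-3-(3-methylbut-2-en-1-yl)phenyl]ethan-1-one
Conditions: PhNEt2, 160 °C, argon
Reagents that add atoms: none
Why: Aromatic Claisen rearrangement ([3,3] shift, then tautomerisation) of the 1,1-dimethylallyl ether delivers a linear prenyl group to an ortho carbon, and the chelated 2-hydroxyacetophenone unit gives the C3–C4 bond the higher double-bond character, so migration should go to C3 between the two oxygens and not to C5.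

Step 4
Reactants: 6 4-hydroxybenzoic acid
Product: 8 4-[(tert-butyldimethylsilyl)oxy]benzoic acid, via bis-silylated acid 7 (not isolated)
Conditions: TBSCl (2.2 equiv), imidazole, DMF, rt; then AcOH/THF/H2O, rt
Reagents that add atoms: tert-butyldimethylsilyl chloride, CC(C)(C)[Si](C)(C)Cl
Why: Silyl protection of both acidic OH groups followed by selective hydrolysis of the far more labile silyl ester should leave the aryl silyl ether and the free acid.

Step 5
Reactants: 5 1-[2,4-dihydroxy-3-(3-methylbut-2-en-1-yl)phenyl]ethan-1-one and 8 4-[(tert-butyldimethylsilyl)oxy]benzoic acid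
Product: 9 4-acetyl-3-hydroxy-2-(3-methylbut-2-en-1-yl)phenyl 4-[(tert-butyldimethylsilyl)oxy]benzoate
Conditions: DCC, DMAP (cat.), CH2Cl2, 0 °C to rt
Reagents that add atoms: none
Why: Steglich esterification should acylate only the 4-OH, since the 2-OH is chelated to the acetyl group and flanked by two ortho substituents.

Step 6
Reactants: 9 4-acetyl-3-hydroxy-2-(3-methylbut-2-en-1-yl)phenyl 4-[(tert-butyldimethylsilyl)oxy]benzoate
Product: 10 4-acetyl-3-methoxy-2-(3-methylbut-2-en-1-yl)phenyl 4-[(tert-butyldimethylsilyl)oxy]benzoate
Conditions: MeOH, PPh3, DIAD, THF, 0 °C to rt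
Reagents that add atoms: methanol, CO
Why: Mitsunobu O-alkylation with methanol methylates the chelated phenol under neutral conditions in which no free phenoxide builds up, so the aryl ester and the aryl silyl ether should neither be cleaved nor migrate.

Step 7
Reactants: 10 4-acetyl-3-methoxy-2-(3-methylbut-2-en-1-yl)phenyl 4-[(tert-butyldimethylsilyl)oxy]benzoate
Product: 12 1-[4-hydroxy-2-methoxy-3-(3-methylbut-2-en-1-yl)phenyl]-3-(4-hydroxyphenyl)propane-1,3-dione (the target), via silyl-protected diketone 11 (not isolated)
Conditions: LiHMDS (2.4 equiv), THF (0.3 M), −78 °C to rt; then AcOH, TBAF, rt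
Reagents that add atoms: none
Why: Proposed new method: LiHMDS first turns the acetyl group of every molecule into its lithium enolate; on warming, the enolate carbon of one molecule adds to the aryl ester carbonyl of another (the para arrangement excludes an intramolecular path), the tetrahedral intermediate expels the ring-A C4' phenoxide, and the β-diketone formed is deprotonated at once, so that all acyl shuttles, enol esters included, drain into the lithium diketonate–phenoxide as the thermodynamic sink. The closest known reaction types are the Baker–Venkataraman O-to-C aroyl transfer of ortho-acyloxyaryl ketones, the Claisen acylation of aryl methyl ketone enolates by aryl benzoates and the C-aroylation of lithium polyanions of hydroxyacetophenones; what is new is the bimolecular head-to-tail transfer within one para-acyloxyaryl ketone. No ring is closed and no stereocentre is formed. The selectivity needed is C-monoacylation, which should be secured because the substrate carries exactly one aroyl group per acetyl group, because ketone enolates outcompete the much less nucleophilic diketonate for the ester, and because O-acylated by-products are themselves acyl donors. The hindered amide base at low temperature limits its own attack on the ester, and the prenyl alkene, the methyl ether and the silyl ether are inert to it. Buffered fluoride then cleaves the aryl silyl ether in the same flask, so that the free diphenolic diketone should be obtained without any acid touching the ortho-prenyl phenol.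

**Compound list**
1 | 1-(2,4-dihydroxyphenyl)ethan-1-one | CC(=O)c1ccc(O)cc1O | starting material
2 | 3-chloro-3-methylbut-1-yne | CC(C)(Cl)C#C | starting material
3 | 1-[2-hydroxy-4-(2-methylbut-3-yn-2-yloxy)phenyl]ethan-1-one | CC(=O)c1ccc(OC(C)(C)C#C)cc1O | intermediate
4 | 1-[2-hydroxy-4-(2-methylbut-3-en-2-yloxy)phenyl]ethan-1-one | CC(=O)c1ccc(OC(C)(C)C=C)cc1O | intermediate
5 | 1-[2,4-dihydroxy-3-(3-methylbut-2-en-1-yl)phenyl]ethan-1-one | CC(=O)c1ccc(O)c(CC=C(C)C)c1O | intermediate
6 | 4-hydroxybenzoic acid | OC(=O)c1ccc(O)cc1 | starting material
7 | tert-butyldimethylsilyl 4-[(tert-butyldimethylsilyl)oxy]benzoate (not isolated) | CC(C)(C)[Si](C)(C)OC(=O)c1ccc(O[Si](C)(C)C(C)(C)C)cc1 | intermediate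
8 | 4-[(tert-butyldimethylsilyl)oxy]benzoic acid | CC(C)(C)[Si](C)(C)Oc1ccc(C(=O)O)cc1 | intermediate
9 | 4-acetyl-3-hydroxy-2-(3-methylbut-2-en-1-yl)phenyl 4-[(tert-butyldimethylsilyl)oxy]benzoate | CC(=O)c1ccc(OC(=O)c2ccc(O[Si](C)(C)C(C)(C)C)cc2)c(CC=C(C)C)c1O | intermediate
10 | 4-acetyl-3-methoxy-2-(3-methylbut-2-en-1-yl)phenyl 4-[(tert-butyldimethylsilyl)oxy]benzoate | COc1c(C(C)=O)ccc(OC(=O)c2ccc(O[Si](C)(C)C(C)(C)C)cc2)c1CC=C(C)C | intermediate
11 | 1-{4-[(tert-butyldimethylsilyl)oxy]phenyl}-3-[4-hydroxy-2-methoxy-3-(3-methylbut-2-en-1-yl)phenyl]propane-1,3-dione (not isolated) | COc1c(C(=O)CC(=O)c2ccc(O[Si](C)(C)C(C)(C)C)cc2)ccc(O)c1CC=C(C)C | intermediate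
12 | 1-[4-hydroxy-2-methoxy-3-(3-methylbut-2-en-1-yl)phenyl]-3-(4-hydroxyphenyl)propane-1,3-dione | COc1c(C(=O)CC(=O)c2ccc(O)cc2)ccc(O)c1CC=C(C)C | target

**Step count**
Total steps: 7. Longest linear sequence: 6 (steps 1, 2, 3, 5, 6, 7).

**Steps most likely to fail**

Step 7 (labelled step). The bimolecular aroyl transfer may stall at partial conversion or be diverted: the amide base may attack the aryl ester, silyl groups may migrate between phenoxides and deactivate the acyl donor, or a second aroyl group may be taken up at carbon. The fallback uses known two-component chemistry; it sets out from 10 and comes back at 11. Transesterification of 10 with catalytic NaOMe in MeOH at 0 °C should release 1-[4-hydroxy-2-methoxy-3-(3-methylbut-2-en-1-yl)phenyl]ethan-1-one F1. Acid 8 would be converted with oxalyl chloride and catalytic DMF in CH2Cl2 into 4-[(tert-butyldimethylsilyl)oxy]benzoyl chloride F2. Treatment of F1 with LiHMDS (3 equiv, THF, −78 °C) should give the phenoxide–enolate dianion, which is C-aroylated by F2 (Claisen acylation of a lithium polyanion of a hydroxyacetophenone) to give 11. This then receives the fluoride treatment of step 7.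

Step 6. The Mitsunobu etherification of a chelated, doubly ortho-substituted phenol may be slow, and any phenoxide that builds up may shuttle the aroyl group between oxygens. The fallback sets out from 5 and comes back at 10; it methylates before the aroyl group is attached. Selective 4-O-protection of 5 (MOMCl, i-Pr2NEt, CH2Cl2) should give 1-[2-hydroxy-4-(methoxymethoxy)-3-(3-methylbut-2-en-1-yl)phenyl]ethan-1-one F3. Methylation (MeI, K2CO3, acetone, reflux) should give 1-[2-methoxy-4-(methoxymethoxy)-3-(3-methylbut-2-en-1-yl)phenyl]ethan-1-one F4. Brief treatment with dilute HCl in MeOH at rt removes the acetal to give the phenol ketone F1 named above, and Steglich esterification of F1 with 8 (DCC, DMAP) gives 10.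

Step 3. Part of the allyl group may migrate to C5, the ortho-prenyl resorcinol may cyclise thermally onto its alkene, or the tertiary ether may fragment. The fallback sets out from 1 and comes back at 5, replacing the sigmatropic route (steps 1–3) by direct C-alkylation. Prenyl bromide in aqueous KOH at rt should alkylate the resorcinolate of 1 at the carbon between the two oxygens, and 5 would be separated from its 5-prenyl isomer and O-alkylated material by chromatography. This fallback makes no new compound (F0).

**Further compounds**
F1 | step 7 | 1-[4-hydroxy-2-methoxy-3-(3-methylbut-2-en-1-yl)phenyl]ethan-1-one | COc1c(C(C)=O)ccc(O)c1CC=C(C)C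
F2 | step 7 | 4-[(tert-butyldimethylsilyl)oxy]benzoyl chloride | CC(C)(C)[Si](C)(C)Oc1ccc(C(Cl)=O)cc1
F3 | step 6 | 1-[2-hydroxy-4-(methoxymethoxy)-3-(3-methylbut-2-en-1-yl)phenyl]ethan-1-one | COCOc1ccc(C(C)=O)c(O)c1CC=C(C)C
F4 | step 6 | 1-[2-methoxy-4-(methoxymethoxy)-3-(3-methylbut-2-en-1-yl)phenyl]ethan-1-one | COCOc1ccc(C(C)=O)c(OC)c1CC=C(C)C
F0 | step 3 | none | none
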